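Ring C carries a hydroxyl on C3 beside the C4 carbonyl; one oxidation level down, in a 3-hydroxychroman-4-one, this C3(OH)–C4(=O) pair is an acyloin, so everything rests on cutting the C3–C4 bond. An intramolecular crossed benzoin, catalysed by a triazolylidene, couples a ring A formyl group (future C4) with a tethered α-aryloxy arylacetaldehyde (future C3): one operation forms C3–C4, closes ring C and brings in the C3 oxygen, and the electron-rich, doubly benzylic C–H on the C8 side chain is never exposed to a powerful oxidant. The precursor is a dialdehyde already holding the O1–C2 ether, two benzyl ethers and the (R)-1-arylethyl group, which is set by hydroxyl-directed asymmetric hydrogenation.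

Key step: step 9

Assumption: 2',4'-dihydroxy-6'-methoxyacetophenone (1) is treated as a purchasable compound, and the ligand antipode in step 3 is chosen to be the one that gives the (R) centre; a pilot run settles the choice.

Step 1
Reactants: 1 2',4'-dihydroxy-6'-methoxyacetophenone
Product: 2 1-[4-(benzyloxy)-2-hydroxy-6-methoxyphenyl]ethan-1-one
Conditions: BnBr (1.05 equiv), K2CO3, acetone, reflux
Reagents that add atoms: benzyl bromide, BrCc1ccccc1
Why: Williamson etherification, in which the 2'-hydroxyl is tied up in a hydrogen bond to the acetyl carbonyl, so the more acidic and unhindered 4'-phenoxide should be the one alkylated by a single equivalent of benzyl bromide.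

Step 2
Reactants: 2 1-[4-(benzyloxy)-2-hydroxy-6-methoxyphenyl]ethan-1-one; 3 1-benzyloxy-4-bromobenzene
Product: 6 5-(benzyloxy)-2-{1-[4-(benzyloxy)phenyl]ethenyl}-3-methoxyphenol, via 4-(benzyloxy)phenylmagnesium bromide 4 (not isolated), via tertiary carbinol 5 (not isolated)
Conditions: 3 (3 equiv), Mg, THF, reflux; then 2, LaCl3·2LiCl, THF, 0 °C to rt; aq NH4Cl; then TsOH·H2O (cat.), toluene, rt
Reagents that add atoms: none
Why: Grignard addition followed by acid-catalysed E1 dehydration, in which the first equivalent of 4 forms the magnesium phenoxide, a further equivalent adds to the chelated ketone (LaCl3·2LiCl suppresses enolisation), and the electron-rich doubly benzylic carbinol 5 should lose water under mild acid to the only alkene open to it.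

Step 3
Reactants: 6 5-(benzyloxy)-2-{1-[4-(benzyloxy)phenyl]ethenyl}-3-methoxyphenol
Product: 7 5-(benzyloxy)-2-{(1R)-1-[4-(benzyloxy)phenyl]ethyl}-3-methoxyphenol
Conditions: H2 (10 bar), [Rh(cod)2]BF4 (2 mol %), the Josiphos ligand 1-[2-(diphenylphosphino)ferrocenyl]ethyldi-tert-butylphosphine (2.2 mol %; whichever enantiomer leads to the (R) product), Et3N, MeOH/THF, 30 °C
Reagents that add atoms: none
Why: Hydroxyl-directed rhodium-catalysed asymmetric hydrogenation of a 2-(1-arylvinyl)phenol, in which the phenoxide binds the cationic rhodium centre and holds the twisted alkene in a chelate, so hydrogen should be delivered to the face selected by the chiral ferrocenyl bisphosphine and set the (R) centre, while the benzyl ethers are inert to the homogeneous catalyst.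

Step 4
Reactants: 7 5-(benzyloxy)-2-{(1R)-1-[4-(benzyloxy)phenyl]ethyl}-3-methoxyphenol
Product: 8 6-(benzyloxy)-3-{(1R)-1-[4-(benzyloxy)phenyl]ethyl}-2-hydroxy-4-methoxybenzaldehyde
Conditions: MgCl2, Et3N, (CH2O)n, MeCN, reflux; then 1 M HCl
Reagents that add atoms: paraformaldehyde (as formaldehyde), C=O
Why: Magnesium-mediated ortho-formylation (Casnati–Skattebøl), in which formaldehyde is delivered inside the magnesium phenoxide to the only free ortho position (the future C4a) and the hydroxymethyl intermediate is oxidised by a second formaldehyde through hydride transfer, so the para position C6 should stay untouched.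

Step 5
Reactants: 9 methyl 4-methoxyphenylacetate
Product: 10 methyl 2-bromo-2-(4-methoxyphenyl)acetate (racemic)
Conditions: NBS, AIBN (cat.), PhCF3, 80 °C
Reagents that add atoms: N-bromosuccinimide, O=C1CCC(=O)N1Br
Why: Wohl–Ziegler bromination, in which hydrogen abstraction gives a radical stabilised by both the ester and the 4-methoxyphenyl ring, so monobromination at the benzylic α-carbon should be clean in a non-polar solvent.

Step 6
Reactants: 8 6-(benzyloxy)-3-{(1R)-1-[4-(benzyloxy)phenyl]ethyl}-2-hydroxy-4-methoxybenzaldehyde; 10 methyl 2-bromo-2-(4-methoxyphenyl)acetate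
Product: 11 methyl 2-[3-(benzyloxy)-6-{(1R)-1-[4-(benzyloxy)phenyl]ethyl}-2-formyl-5-methoxyphenoxy]-2-(4-methoxyphenyl)acetate (both epimers at the α-carbon)
Conditions: Cs2CO3, DMF, rt to 40 °C
Reagents that add atoms: none
Why: Williamson etherification by SN2 displacement, in which the α-bromo arylacetate is activated by the adjacent ester and aryl group and cannot eliminate, so the caesium phenoxide of 8 should be alkylated on oxygen despite its two ortho substituents; the future C2 forms as both epimers, which is of no consequence.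

Step 7
Reactants: 11 methyl 2-[3-(benzyloxy)-6-{(1R)-1-[4-(benzyloxy)phenyl]ethyl}-2-formyl-5-methoxyphenoxy]-2-(4-methoxyphenyl)acetate
Product: 12 2-[3-(benzyloxy)-6-{(1R)-1-[4-(benzyloxy)phenyl]ethyl}-2-(hydroxymethyl)-5-methoxyphenoxy]-2-(4-methoxyphenyl)ethan-1-ol (both epimers)
Conditions: LiAlH4, THF, 0 °C to rt; H2O, aq NaOH work-up
Reagents that add atoms: none
Why: Hydride reduction with LiAlH4 should take the ester and the aryl aldehyde to primary alcohols in one operation, leaving the aryl ethers and the diarylethane centre untouched.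

Step 8
Reactants: 12 2-[3-(benzyloxy)-6-{(1R)-1-[4-(benzyloxy)phenyl]ethyl}-2-(hydroxymethyl)-5-methoxyphenoxy]-2-(4-methoxyphenyl)ethan-1-ol
Product: 13 6-(benzyloxy)-3-{(1R)-1-[4-(benzyloxy)phenyl]ethyl}-4-methoxy-2-[1-(4-methoxyphenyl)-2-oxoethoxy]benzaldehyde (both epimers at the future C2)
Conditions: Dess–Martin periodinane (2.6 equiv), NaHCO3, CH2Cl2, 0 °C to rt; crude used at once
Reagents that add atoms: none
Why: Dess–Martin oxidation should convert both primary alcohols to aldehydes under buffered, near-neutral conditions that spare the acid-sensitive trialkoxybenzyl alcohol and limit enolisation of the α-aryloxy aldehyde, which is carried forward without storage.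

Step 9
Reactants: 13 6-(benzyloxy)-3-{(1R)-1-[4-(benzyloxy)phenyl]ethyl}-4-methoxy-2-[1-(4-methoxyphenyl)-2-oxoethoxy]benzaldehyde
Product: 14 5-(benzyloxy)-8-{(1R)-1-[4-(benzyloxy)phenyl]ethyl}-3-hydroxy-7-methoxy-2-(4-methoxyphenyl)chroman-4-one (mixture of isomers at C2 and C3)
Conditions: 2-(pentafluorophenyl)-6,7-dihydro-5H-pyrrolo[2,1-c][1,2,4]triazol-2-ium tetrafluoroborate (20 mol %), iPr2NEt (20 mol %), CH2Cl2 (0.01 M), Ar, rt to 40 °C
Reagents that add atoms: none
Why: iPr2NEt releases the triazolylidene, which adds to a formyl group; proton transfer gives the hydroxy-enamine (Breslow intermediate), this acyl anion equivalent attacks the second formyl carbon, and collapse of the adduct frees the carbene and the ketol. The closest known reaction type is the carbene-catalysed intramolecular crossed benzoin cyclisation that turns tethered dicarbonyl compounds into 3-hydroxychroman-4-ones and dialdehydes into cyclic acyloins. Ring C closes in the 6-exo-trig mode, the O1–C2 ether and C8a holding the two carbonyl carbons within reach of each other. The new C3 carbinol centre is not controlled by design and should form as a mixture under the influence of the existing C2 centre only; this is harmless because C2 and C3 both become sp2 in step 10, and the (R) centre on the C8 side chain is remote and not acidic. The step needs ring closure to beat intermolecular benzoin, aldol chemistry of the acidic C2–H and loss of the ring A aryloxide from a Breslow intermediate on the C3 aldehyde; the six-membered tether, high dilution, a weak amine base and the absence of free phenols (both are benzylated) should secure this. Donor and acceptor roles need not be controlled, since the isomeric 4-hydroxy-3-ketone shares the enediol of 14 and would be oxidised to the same dione in step 10.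

Step 10
Reactants: 14 5-(benzyloxy)-8-{(1R)-1-[4-(benzyloxy)phenyl]ethyl}-3-hydroxy-7-methoxy-2-(4-methoxyphenyl)chroman-4-one
Product: 16 5-(benzyloxy)-8-{(1R)-1-[4-(benzyloxy)phenyl]ethyl}-3-hydroxy-7-methoxy-2-(4-methoxyphenyl)-4H-chromen-4-one, via chromane-3,4-dione 15 (not isolated)
Conditions: Cu(OAc)2·H2O (2.5 equiv), AcOH/H2O (4:1), 80 °C, N2
Reagents that add atoms: none
Why: Oxidation of an α-ketol by divalent copper, the benzoin-to-benzil reaction type, should bring every ketol isomer to dione 15, whose C2–H enolises at once to the aromatic 3-hydroxy-4-pyranone, and this mild one-electron oxidant leaves the doubly benzylic C–H on the C8 side chain alone.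

Step 11
Reactants: 16 5-(benzyloxy)-8-{(1R)-1-[4-(benzyloxy)phenyl]ethyl}-3-hydroxy-7-methoxy-2-(4-methoxyphenyl)-4H-chromen-4-one
Product: 17 3,5-dihydroxy-8-[(1R)-1-(4-hydroxyphenyl)ethyl]-7-methoxy-2-(4-methoxyphenyl)-4H-chromen-4-one (CNP0223021.1)
Conditions: H2 (1 atm), 10% Pd/C, EtOAc/MeOH, rt
Reagents that add atoms: none
Why: Catalytic hydrogenolysis of the two benzyl aryl ethers over Pd/C at ambient pressure, under which the flavonol ring and the C–C bonds of the 1,1-diarylethane centre should be inert, so the (R) configuration is retained.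

Compound list
1 | 2',4'-dihydroxy-6'-methoxyacetophenone | CC(=O)c1c(O)cc(O)cc1OC | starting material
2 | 1-[4-(benzyloxy)-2-hydroxy-6-methoxyphenyl]ethan-1-one | CC(=O)c1c(O)cc(OCc2ccccc2)cc1OC | intermediate
3 | 1-benzyloxy-4-bromobenzene | Brc1ccc(OCc2ccccc2)cc1 | starting material
4 | 4-(benzyloxy)phenylmagnesium bromide | Br[Mg]c1ccc(OCc2ccccc2)cc1 | intermediate
5 | 5-(benzyloxy)-2-{1-[4-(benzyloxy)phenyl]-1-hydroxyethyl}-3-methoxyphenol (racemic tertiary carbinol) | CC(O)(c1ccc(OCc2ccccc2)cc1)c1c(O)cc(OCc2ccccc2)cc1OC | intermediate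
6 | 5-(benzyloxy)-2-{1-[4-(benzyloxy)phenyl]ethenyl}-3-methoxyphenol | C=C(c1ccc(OCc2ccccc2)cc1)c1c(O)cc(OCc2ccccc2)cc1OC | intermediate
7 | 5-(benzyloxy)-2-{(1R)-1-[4-(benzyloxy)phenyl]ethyl}-3-methoxyphenol | COc1cc(OCc2ccccc2)cc(O)c1[C@H](C)c1ccc(OCc2ccccc2)cc1 | intermediate
8 | 6-(benzyloxy)-3-{(1R)-1-[4-(benzyloxy)phenyl]ethyl}-2-hydroxy-4-methoxybenzaldehyde | COc1cc(OCc2ccccc2)c(C=O)c(O)c1[C@H](C)c1ccc(OCc2ccccc2)cc1 | intermediate
9 | methyl 4-methoxyphenylacetate | COC(=O)Cc1ccc(OC)cc1 | starting material
10 | methyl 2-bromo-2-(4-methoxyphenyl)acetate (racemic) | COC(=O)C(Br)c1ccc(OC)cc1 | intermediate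
11 | methyl 2-[3-(benzyloxy)-6-{(1R)-1-[4-(benzyloxy)phenyl]ethyl}-2-formyl-5-methoxyphenoxy]-2-(4-methoxyphenyl)acetate (both epimers at the α-carbon) | COC(=O)C(Oc1c(C=O)c(OCc2ccccc2)cc(OC)c1[C@H](C)c1ccc(OCc2ccccc2)cc1)c1ccc(OC)cc1 | intermediate
12 | 2-[3-(benzyloxy)-6-{(1R)-1-[4-(benzyloxy)phenyl]ethyl}-2-(hydroxymethyl)-5-methoxyphenoxy]-2-(4-methoxyphenyl)ethan-1-ol (both epimers) | OCC(Oc1c(CO)c(OCc2ccccc2)cc(OC)c1[C@H](C)c1ccc(OCc2ccccc2)cc1)c1ccc(OC)cc1 | intermediate
13 | 6-(benzyloxy)-3-{(1R)-1-[4-(benzyloxy)phenyl]ethyl}-4-methoxy-2-[1-(4-methoxyphenyl)-2-oxoethoxy]benzaldehyde (both epimers at the future C2) | O=CC(Oc1c(C=O)c(OCc2ccccc2)cc(OC)c1[C@H](C)c1ccc(OCc2ccccc2)cc1)c1ccc(OC)cc1 | intermediate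
14 | 5-(benzyloxy)-8-{(1R)-1-[4-(benzyloxy)phenyl]ethyl}-3-hydroxy-7-methoxy-2-(4-methoxyphenyl)chroman-4-one (mixture at C2 and C3) | COc1ccc(C2Oc3c([C@H](C)c4ccc(OCc5ccccc5)cc4)c(OC)cc(OCc4ccccc4)c3C(=O)C2O)cc1 | intermediate
15 | 5-(benzyloxy)-8-{(1R)-1-[4-(benzyloxy)phenyl]ethyl}-7-methoxy-2-(4-methoxyphenyl)chromane-3,4-dione | COc1ccc(C2Oc3c([C@H](C)c4ccc(OCc5ccccc5)cc4)c(OC)cc(OCc4ccccc4)c3C(=O)C2=O)cc1 | intermediate
16 | 5-(benzyloxy)-8-{(1R)-1-[4-(benzyloxy)phenyl]ethyl}-3-hydroxy-7-methoxy-2-(4-methoxyphenyl)-4H-chromen-4-one | COc1ccc(-c2oc3c([C@H](C)c4ccc(OCc5ccccc5)cc4)c(OC)cc(OCc4ccccc4)c3c(=O)c2O)cc1 | intermediate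
17 | 3,5-dihydroxy-8-[(1R)-1-(4-hydroxyphenyl)ethyl]-7-methoxy-2-(4-methoxyphenyl)-4H-chromen-4-one | COc1ccc(-c2oc3c([C@H](C)c4ccc(O)cc4)c(OC)cc(O)c3c(=O)c2O)cc1 | target

Total step count: 11. Longest linear sequence: 10 steps (steps 1–4 and 6–11, from 1 to 17); step 5 is a one-step side branch.

Steps most likely to fail

Step 9. The Breslow intermediate may form on the C3 aldehyde and expel the ring A aryloxide (redox isomerisation to an aryl ester). The acidic C2–H may also divert the dialdehyde into aldol closure, or carbene addition to the doubly ortho-substituted ring A aldehyde may be too slow for turnover. Fallback: setting out from dialdehyde 13, SmI2 (THF, t-BuOH, −78 °C) should close the same C3–C4 bond by intramolecular reductive pinacol coupling. This gives the protected flavan-3,4-diol 5-(benzyloxy)-8-{(1R)-1-[4-(benzyloxy)phenyl]ethyl}-7-methoxy-2-(4-methoxyphenyl)chromane-3,4-diol F1. Oxidation of both carbinols with 2-iodoxybenzoic acid in DMSO at rt should lead through dione 15 to its tautomer, so the route is rejoined at 16 and step 10 is not needed.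

Step 3. Facial selectivity may be poor, or turnover may stall, at the hindered, twisted and electron-rich 1,1-diarylethene. Fallback: setting out from alkene 6, ionic hydrogenation (Et3SiH, CF3CO2H, CH2Cl2, 0 °C) should give the racemic phenol 5-(benzyloxy)-2-{1-[4-(benzyloxy)phenyl]ethyl}-3-methoxyphenol F2. Preparative chromatography on a chiral stationary phase (amylose tris(3,5-dimethylphenylcarbamate), supercritical CO2/MeOH) then separates the enantiomers, and the route is rejoined at 7.

Step 6. O-Alkylation of the hindered, hydrogen-bonded phenoxide may be slow, and the base may drive aldol closure of the product onto the ortho formyl group. Fallback: setting out from ester 9, diazo transfer (4-acetamidobenzenesulfonyl azide, DBU, MeCN) should give methyl 2-diazo-2-(4-methoxyphenyl)acetate F3. Its O–H insertion into phenol 8, catalysed by Rh2(OAc)4 (CH2Cl2, rt, slow addition), forms the same ether under neutral conditions, and the route is rejoined at 11.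

Further compounds
F1 | step 9 | 5-(benzyloxy)-8-{(1R)-1-[4-(benzyloxy)phenyl]ethyl}-7-methoxy-2-(4-methoxyphenyl)chromane-3,4-diol (mixture of isomers) | COc1ccc(C2Oc3c([C@H](C)c4ccc(OCc5ccccc5)cc4)c(OC)cc(OCc4ccccc4)c3C(O)C2O)cc1
F2 | step 3 | racemic 5-(benzyloxy)-2-{1-[4-(benzyloxy)phenyl]ethyl}-3-methoxyphenol | COc1cc(OCc2ccccc2)cc(O)c1C(C)c1ccc(OCc2ccccc2)cc1
F3 | step 6 | methyl 2-diazo-2-(4-methoxyphenyl)acetate | COC(=O)C(=[N+]=[N-])c1ccc(OC)cc1
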